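**Assumption:** the target has upper unit (2R,3S,4R) and lower unit (2R,3S), and commercial (+)-dihydromyricetin is the natural (2R,3R) enantiomer, recrystallised to full optical purity if needed.

## Retrosynthetic overview

1. Target 11 comes from 10 by one hydrogenolysis that removes twelve O-benzyl groups and the C8 bromine.
2. Interflavan bond C4(upper)–C6(lower): the C4 carbonyl carbon of the upper flavanone is used as a donor (N-tosylhydrazone 8, then diazo carbon 9) and joined at palladium to C6 of aryl iodide 7. Both carbons are acceptors in their ordinary form (C=O and C–I); formate ends the cycle, so C4 keeps one hydrogen and its configuration is set here.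
3. Both 8 and 7 come from one intermediate, hexa-O-benzyl-dihydromyricetin 3 (7 by C4 deoxygenation to 5, then C8 bromination and C6 iodination).
4. 3 comes from (+)-dihydromyricetin 1. No ring is formed anywhere: rings A, B and C of both units and their 2,3-trans stereocentres are taken intact from 1.

## Route

Step 1
Reactants: 1 (+)-dihydromyricetin
Product: 2 5,7,3',4',5'-penta-O-benzyl-dihydromyricetin
Conditions: BnBr (6 equiv), K2CO3 (6 equiv), DMF, Ar, rt to 45 °C
Reagents that add atoms: benzyl bromide, BrCc1ccccc1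
Why: Williamson etherification of the five phenoxides; carbonate does not alkylate the secondary 3-OH and no stereocentre is touched.

Step 2
Reactants: 2 5,7,3',4',5'-penta-O-benzyl-dihydromyricetin
Product: 3 3,5,7,3',4',5'-hexa-O-benzyl-dihydromyricetin
Conditions: BnBr (3 equiv), Ag2O (2 equiv), 4 Å MS, CH2Cl2, dark, rt to 40 °C
Reagents that add atoms: benzyl bromide, BrCc1ccccc1
Why: Silver-oxide-assisted (Purdie-type) Williamson benzylation works by halide abstraction without forming an alkoxide or enolate, so the base-labile flavanonol should neither ring-open nor epimerise at C2 or C3.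

Step 3
Reactants: 3 3,5,7,3',4',5'-hexa-O-benzyl-dihydromyricetin
Product: 5 hexa-O-benzyl-(+)-gallocatechin, via flavan-4-ol 4 (not isolated)
Conditions: NaBH4, THF/MeOH, 0 °C; then crude alcohol added slowly to Et3SiH (8 equiv), TFA (5 equiv), CH2Cl2, −20 to 0 °C
Reagents that add atoms: none
Why: Borohydride reduction of the aryl ketone, then ionic hydrogenation (Kursanov–Parnes) through the 5,7-dialkoxy-stabilised C4 cation, removes the C4 oxygen; C2 and C3 are not involved and the C4 centre of 4 is erased (inverse addition to excess silane suppresses self-condensation of the cation).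

Step 4
Reactants: 5 hexa-O-benzyl-(+)-gallocatechin
Product: 7 hexa-O-benzyl-8-bromo-6-iodogallocatechin, via C8-bromide 6 (not isolated)
Conditions: NBS (1.0 equiv), CH2Cl2, −78 to 0 °C; then NIS (1.1 equiv), TFA (10 mol %), 0 °C to rt
Reagents that add atoms: N-bromosuccinimide, BrN1C(=O)CCC1=O; N-iodosuccinimide, IN1C(=O)CCC1=O
Why: Two successive electrophilic aromatic halogenations on ring A: NBS takes the less hindered C8 (the established selectivity for benzylated flavan-3-ols), and NIS then iodinates C6, the only ring A position left and activated by three oxygens; no stereocentre is involved.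

Step 5
Reactants: 3 3,5,7,3',4',5'-hexa-O-benzyl-dihydromyricetin
Product: 8 N-tosylhydrazone of hexa-O-benzyl-dihydromyricetin (E/Z mixture at C=N, inconsequential)
Conditions: TsNHNH2 (1.5 equiv), PPTS (10 mol %), THF/EtOH, 65 °C
Reagents that add atoms: p-toluenesulfonyl hydrazide, Cc1ccc(cc1)S(=O)(=O)NN
Why: Acid-catalysed hydrazone condensation turns the C4 carbonyl into a diazo precursor; the weakly acidic conditions leave C2 and C3 unchanged.

Step 6
Reactants: 8 N-tosylhydrazone of hexa-O-benzyl-dihydromyricetin (1.3 equiv); 7 hexa-O-benzyl-8-bromo-6-iodogallocatechin (1.0 equiv)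
Product: 10 benzylated derivative of the target (twelve O-benzyl groups, 8-bromo on the lower unit), via diazoflavan 9 (not isolated)
Conditions: Pd(PPh3)4 (10 mol %), K2CO3 (3 equiv), HCO2K (2 equiv), 1,4-dioxane, 100 °C
Reagents that add atoms: none
Why: Proposed new method: Bamford–Stevens loss of sulfinate from the potassium salt of 8 gives diazo compound 9, whose C4 (the former carbonyl carbon, now a carbon donor) attacks ArPdI(PPh3)2 formed from the C6–I bond of 7 (Pd(PPh3)4 inserts into the aryl iodide far faster than into the hindered C8–Br); loss of N2 gives the carbene complex ArPdI(PPh3)(=CR2) and the aryl group migrates to C4 on the face anti to the 3-benzyloxy group, which leaves palladium syn to that ether and anti to H3, so the syn β-hydride elimination that normally ends a Barluenga coupling is geometrically impossible in ring C and the benzylic palladium is instead taken by formate (decarboxylation to Pd–H, then C–H reductive elimination with retention), placing H4 cis to the 3-oxygen and the new aryl group trans to it (4α); insertion on the wrong face has a syn H3 and should drain away as the enol ether, not as the C4 epimer; the closest known reaction types are the Barluenga cross-coupling of N-tosylhydrazones with aryl halides and its formate-terminated reductive variant used for triarylmethanes.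

Step 7
Reactants: 10 benzylated derivative of the target (twelve O-benzyl groups, 8-bromo on the lower unit)
Product: 11 CNP0286965.2
Conditions: H2 (1 atm), Pd(OH)2/C, Et3N (2 equiv), THF/MeOH/H2O, rt
Reagents that add atoms: none
Why: Catalytic hydrogenolysis cleaves all twelve benzyl ethers and hydrodehalogenates C8–Br in one operation, as is standard for bromine-capped benzylated proanthocyanidins; Et3N takes up the HBr so the acid-labile interflavan bond survives, and the five stereocentres are untouched.

## Compound list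

1 | (+)-dihydromyricetin, (2R,3R)-3,5,7-trihydroxy-2-(3,4,5-trihydroxyphenyl)chroman-4-one | Oc1cc(O)c2c(c1)O[C@H](c1cc(O)c(O)c(O)c1)[C@@H](O)C2=O | starting material
2 | 5,7,3',4',5'-penta-O-benzyl-dihydromyricetin, (2R,3R) | c1ccccc1COc1cc(OCc3ccccc3)c2c(c1)O[C@H](c1cc(OCc3ccccc3)c(OCc3ccccc3)c(OCc3ccccc3)c1)[C@@H](O)C2=O | intermediate
3 | 3,5,7,3',4',5'-hexa-O-benzyl-dihydromyricetin, (2R,3R) | c1ccccc1COc1cc(OCc3ccccc3)c2c(c1)O[C@H](c1cc(OCc3ccccc3)c(OCc3ccccc3)c(OCc3ccccc3)c1)[C@@H](OCc3ccccc3)C2=O | intermediate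
4 | hexa-O-benzyl-flavan-4-ol (hexa-O-benzyl-leucodelphinidin), (2R,3S,4R), 3,4-trans major | c1ccccc1COc1cc(OCc3ccccc3)c2c(c1)O[C@H](c1cc(OCc3ccccc3)c(OCc3ccccc3)c(OCc3ccccc3)c1)[C@@H](OCc3ccccc3)[C@@H]2O | intermediate
5 | hexa-O-benzyl-(+)-gallocatechin, (2R,3S) | c1ccccc1COc1cc(OCc3ccccc3)c2c(c1)O[C@H](c1cc(OCc3ccccc3)c(OCc3ccccc3)c(OCc3ccccc3)c1)[C@@H](OCc3ccccc3)C2 | intermediate
6 | hexa-O-benzyl-8-bromogallocatechin, (2R,3S) | c1ccccc1COc1cc(OCc3ccccc3)c2c(c1Br)O[C@H](c1cc(OCc3ccccc3)c(OCc3ccccc3)c(OCc3ccccc3)c1)[C@@H](OCc3ccccc3)C2 | intermediate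
7 | hexa-O-benzyl-8-bromo-6-iodogallocatechin, (2R,3S) | c1ccccc1COc1c(I)c(OCc3ccccc3)c2c(c1Br)O[C@H](c1cc(OCc3ccccc3)c(OCc3ccccc3)c(OCc3ccccc3)c1)[C@@H](OCc3ccccc3)C2 | intermediate
8 | N-tosylhydrazone of 3, (2R,3S) | c1ccccc1COc1cc(OCc3ccccc3)c2c(c1)O[C@H](c1cc(OCc3ccccc3)c(OCc3ccccc3)c(OCc3ccccc3)c1)[C@@H](OCc3ccccc3)C2=NNS(=O)(=O)c1ccc(C)cc1 | intermediate
9 | (2R,3S)-4-diazo-hexa-O-benzylflavan | c1ccccc1COc1cc(OCc3ccccc3)c2c(c1)O[C@H](c1cc(OCc3ccccc3)c(OCc3ccccc3)c(OCc3ccccc3)c1)[C@@H](OCc3ccccc3)C2=[N+]=[N-] | intermediate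
10 | benzylated derivative of the target (twelve O-benzyl groups, 8-bromo on the lower unit); upper unit 2,3-trans-3,4-trans, lower unit (2R,3S) | c1ccccc1COc1cc(OCc3ccccc3)c2c(c1)O[C@H](c1cc(OCc3ccccc3)c(OCc3ccccc3)c(OCc3ccccc3)c1)[C@@H](OCc3ccccc3)[C@@H]2c1c(OCc3ccccc3)c(Br)c2c(c1OCc3ccccc3)C[C@H](OCc3ccccc3)[C@@H](c1cc(OCc3ccccc3)c(OCc3ccccc3)c(OCc3ccccc3)c1)O2 | intermediate
11 | (2R,3S,4R)-2-(3,4,5-trihydroxyphenyl)-4-[(2R,3S)-3,5,7-trihydroxy-2-(3,4,5-trihydroxyphenyl)chroman-6-yl]chromane-3,5,7-triol | Oc1cc(O)c2c(c1)O[C@H](c1cc(O)c(O)c(O)c1)[C@@H](O)[C@@H]2c1c(O)cc2c(c1O)C[C@H](O)[C@@H](c1cc(O)c(O)c(O)c1)O2 | target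

## Step count and risks

Total steps: 7. Longest linear sequence: 6 (steps 1, 2, 3, 4, 6, 7); the hydrazone branch (steps 1, 2, 5) joins at step 6.

**Step 6 (most likely to fail).** Formate may reduce ArPdI(PPh3)2 before the diazo carbon is captured (returning 6), diazo compound 9 may undergo a thermal 1,2-hydrogen shift to the enol ether, and the bond being made is very congested. The fallback sets out from 7 and comes back to the route at 10. Iodine–magnesium exchange on 7 with iPrMgCl·LiCl (THF, −40 °C; the C–I bond exchanges, C–Br does not) gives (hexa-O-benzyl-8-bromogallocatechin-6-yl)magnesium chloride F1. Quenching with B(OMe)3 and aqueous NH4Cl gives hexa-O-benzyl-8-bromogallocatechin-6-boronic acid F2. Heating 8 with F2 and K2CO3 in dioxane at 110 °C, with no transition metal, lets the diazo carbon of 9 add to boron; the aryl group then shifts from boron to C4 with loss of N2 to give the tertiary benzylic boronic acid F3, which is protodeboronated in the same pot to 10. C4 still reacts as the diazo donor carbon, but the C–C bond forms by a 1,2-shift on boron rather than at palladium. Stereocontrol at C4 is less secure here, and any 4β epimer would be removed by chromatography.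

**Step 2.** The hindered α-ketol may benzylate slowly, or Ag2O may oxidise it towards the flavonol.

**Step 5.** The ketone is a vinylogous ester flanked by the 5- and 3-benzyloxy groups, so condensation with the bulky sulfonyl hydrazide may stall. The fallback sets out from 3 and comes back at 9. Condensation with the smaller N2H4·H2O (cat. AcOH, THF/EtOH, 60 °C) gives the N-unsubstituted hydrazone of hexa-O-benzyl-dihydromyricetin F4. Oxidation with activated MnO2 (CH2Cl2, 0 °C) gives a solution of diazo compound 9 without base, which is added slowly to the Pd(PPh3)4, 7 and HCO2K mixture of step 6.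

Further compounds
F1 | step 6 | (hexa-O-benzyl-8-bromogallocatechin-6-yl)magnesium chloride | c1ccccc1COc1c([Mg]Cl)c(OCc3ccccc3)c2c(c1Br)O[C@H](c1cc(OCc3ccccc3)c(OCc3ccccc3)c(OCc3ccccc3)c1)[C@@H](OCc3ccccc3)C2
F2 | step 6 | hexa-O-benzyl-8-bromogallocatechin-6-boronic acid | c1ccccc1COc1c(B(O)O)c(OCc3ccccc3)c2c(c1Br)O[C@H](c1cc(OCc3ccccc3)c(OCc3ccccc3)c(OCc3ccccc3)c1)[C@@H](OCc3ccccc3)C2
F3 | step 6 | C4-boronic acid of 10 (aryl group anti to the 3-benzyloxy group, boron syn) | c1ccccc1COc1cc(OCc3ccccc3)c2c(c1)O[C@H](c1cc(OCc3ccccc3)c(OCc3ccccc3)c(OCc3ccccc3)c1)[C@@H](OCc3ccccc3)[C@]2(B(O)O)c1c(OCc3ccccc3)c(Br)c2c(c1OCc3ccccc3)C[C@H](OCc3ccccc3)[C@@H](c1cc(OCc3ccccc3)c(OCc3ccccc3)c(OCc3ccccc3)c1)O2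
F4 | step 5 | N-unsubstituted hydrazone of hexa-O-benzyl-dihydromyricetin, (2R,3S) | c1ccccc1COc1cc(OCc3ccccc3)c2c(c1)O[C@H](c1cc(OCc3ccccc3)c(OCc3ccccc3)c(OCc3ccccc3)c1)[C@@H](OCc3ccccc3)C2=NN
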